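## Structural features

The target is a bisabolane: a cyclohexanone ring (locants C1–C6: C1 bears the 3-methylbutanoyloxy group, C2 is the ketone, C3 carries the methyl group, C6 carries the side chain) joined at C6 to a chain in which C7 is the spiro-oxirane carbon (oxirane CH2 = C14), C8 a ketone, C9=C10 an E alkene and C11 the carbon bearing the hydroperoxide and two methyl groups. It has five stereocentres, 1S,3S,4S,6R,7R: four on the ring and the exocyclic quaternary C7 directly next to C6. On the ring the acyloxy group at C1 is trans to the C6 substituent, whereas the C3–C4 oxirane oxygen is cis to it (this face is called β below). The fragile groups are the tertiary allylic hydroperoxide, two α,β-epoxy ketones, the α-acyloxy ketone with its epimerisable C1, and the enone. Skeleton and C6 map onto (R)-carvone, so the real difficulty is oxygen placement: an external peroxide nucleophile is expected to add to such an enone anti to the C6 substituent (the wrong 3α,4α oxirane), and C7 is a quaternary centre with little bias from the ring. The key step exploits that C4 is 1,3 to C6 and that C8, two bonds from C6, is oxygenated: a C8–O–O unit held by C7 on C6 can reach C4 only across the β face, so the side chain can hand an oxygen atom to the ring enone with the required cis relationship.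

## Logic of the disconnections

12 to 11: the C11–O bond is cut and the C9=C10 alkene moved back to C10=C11 (retro-Schenck ene). The hydroperoxide is the most fragile group and must come last. This removes the peroxide and the conjugated E-enone in one stroke. The forward step must abstract hydrogen from C9 rather than from a methyl group.

11 to 8: the C8–C9 bond is cut (through 10 and 9: oxidation, cross-metathesis, allylation). The C9–C13 unit is a simple prenyl group, and C8 is left as an aldehyde on the spiro-oxirane. The forward allylation must select the aldehyde of 8 over the C2 ketone and the ester.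

8 to 6: the C7–O and C14–O bonds of the spiro-oxirane are cut (through 7). C7 becomes the sp2 carbon of a 2-substituted allylic alcohol, a substrate class for which reagent-controlled epoxidation is reliable. The forward step must let the tartrate override any bias from C6.

6 to 4 (key disconnection): the C3–O and C4–O bonds of the ring oxirane are cut and that oxygen is reconnected to the oxygen on C8. The oxirane oxygen of 6 is thus the terminal oxygen of the hydroperoxide in 4. This removes two stereocentres and one ring, and the precursor is a plain carvone-type enone. The forward step needs intramolecular delivery to outrun any bimolecular oxygen transfer. In one sentence: an allylic hydroperoxide placed on C8 by an ene reaction passes its terminal oxygen across the ring to its own enone.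

4 to 3: the C8–O bond is cut with return of the alkene to the isopropenyl position (retro-Schenck ene). The forward step must take hydrogen from the methyl group, not from C6–H, and must leave the electron-poor ring alkene alone.

3 to 1: the ester C–O bond and the C1–O bond are cut (through 2). This leaves a commercial terpene ketone that already holds all ring carbons, C7, C8, C14 and the C6 stereocentre. The forward hydroxylation must enter anti to the isopropenyl group.

## Other disconnections considered

Alternative 1: cut the C3–O and C4–O bonds to an external peroxide, i.e. intermolecular Weitz–Scheffer epoxidation of enone 3 (H2O2, NaOH). This is the first plan that comes to mind. The nucleophile should attack C4 axially and anti to the C6 substituent, as 5-substituted cyclohexenones normally do, and give A1, the 3α,4α-oxirane, which is the wrong relative configuration. Correcting this needs a 1,2-reduction, a hydroxyl-directed epoxidation and a re-oxidation, and C8 still has to be oxidised separately. The chosen plan does both jobs in steps 3 and 4.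

Alternative 2: cut the C6–C7 bond by an Ireland–Claisen rearrangement of ester A2 (from (S)-cyclohex-2-en-1-ol and 2,2-dimethyl-1,3-dioxolane-4-carboxylic acid; LiN(iPr)2, Me3SiCl) to acid A3. Suprafacial transfer would set C6, and a chelated enolate could set C7. It leaves a bare cyclohexene, however: the C1 oxygen, the C2 ketone, the C3 methyl group and the C3–C4 oxirane would all have to be added afterwards, roughly doubling the step count. Cyclohexenyl esters can also rearrange through either chair or boat transition states, which makes the C7 outcome hard to defend.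

Alternative 3: cut the C7–C8 bond. Chloromethyl ketone A4 (from 3 by ene-type chlorination and ozonolysis) would take up 2-lithio-2-(3-methylbut-2-enyl)-1,3-dithiane, and the alkoxide would close the oxirane to give A5. This joins the whole chain and forms the spiro-oxirane in one operation. C7 would be controlled only by Felkin–Anh induction from C6, the soft and basic anion can enolise or alkylate the α-chloro ketone, and the C2 carbonyl would have to be carried as a protected alcohol. The route is longer and its key step is less well controlled than a tartrate-directed epoxidation.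

Key step: step 4

Remark: the configuration is taken as drawn in the SMILES (1-acyloxy trans and 3,4-oxirane cis to the C6 substituent; 7R). The C8 carbinol epimers of 9 and 10 are carried as a mixture because C8 ends as a ketone.

## Route

Step 1
Reactants: 1 (R)-(−)-carvone
Product: 2 (5S,6S)-6-hydroxy-2-methyl-5-(prop-1-en-2-yl)cyclohex-2-en-1-one (trans-6-hydroxycarvone; the new OH is on C1 of the locants used here)
Conditions: KN(SiMe3)2, THF, −78 °C; 2-(phenylsulfonyl)-3-phenyloxaziridine; AcOH
Reagents that add atoms: 2-(phenylsulfonyl)-3-phenyloxaziridine (Davis oxaziridine), O=S(=O)(N1OC1c1ccccc1)c1ccccc1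
Why: Davis enolate hydroxylation; kinetic α′-deprotonation gives the cross-conjugated enolate and the oxaziridine oxygen should enter anti to the adjacent isopropenyl group (1S, trans), which is also the thermodynamically preferred diequatorial isomer at this epimerisable centre.

Step 2
Reactants: 2 (5S,6S)-6-hydroxy-2-methyl-5-(prop-1-en-2-yl)cyclohex-2-en-1-one
Product: 3 (1S,6S)-3-methyl-2-oxo-6-(prop-1-en-2-yl)cyclohex-3-en-1-yl 3-methylbutanoate
Conditions: 3-methylbutanoic anhydride, Et3N, DMAP (cat.), CH2Cl2, 0 °C
Reagents that add atoms: 3-methylbutanoic anhydride, CC(C)CC(=O)OC(=O)CC(C)C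
Why: DMAP-catalysed acylation of the secondary α-ketol; no stereocentre is formed and the mild conditions should avoid enediol isomerisation.

Step 3
Reactants: 3 (1S,6S)-3-methyl-2-oxo-6-(prop-1-en-2-yl)cyclohex-3-en-1-yl 3-methylbutanoate
Product: 4 (1S,6S)-6-(3-hydroperoxyprop-1-en-2-yl)-3-methyl-2-oxocyclohex-3-en-1-yl 3-methylbutanoate
Conditions: O2, tetraphenylporphyrin (cat.), hν (>495 nm), CDCl3, 0 °C
Reagents that add atoms: dioxygen, O=O
Why: Schenck ene reaction; the enone alkene is electron-poor and inert to singlet oxygen, so oxygen adds to the terminal CH2 of the isopropenyl group with hydrogen abstraction from the methyl group (C6–H lies in the alkene plane and is poorly aligned), giving the 2-substituted allyl hydroperoxide without any new stereocentre.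

Step 4
Reactants: 4 (1S,6S)-6-(3-hydroperoxyprop-1-en-2-yl)-3-methyl-2-oxocyclohex-3-en-1-yl 3-methylbutanoate
Product: 6 (1S,3S,4S,6S)-3,4-epoxy-6-(3-hydroxyprop-1-en-2-yl)-3-methyl-2-oxocyclohexyl 3-methylbutanoate (oxirane β, cis to the C6 substituent), via bridged 1,2-dioxepane peroxy enolate 5 (not isolated)
Conditions: DBU (1.2 equiv), CH2Cl2 (2 mM), 0 °C to rt
Reagents that add atoms: none
Why: Proposed new method: DBU deprotonates the C8 hydroperoxide, the peroxide anion adds to C4 of the enone in a seven-membered 7-exo-trig conjugate addition to give bridged peroxy enolate 5, and the enolate carbon C3 then displaces the proximal peroxide oxygen (3-exo-tet at oxygen, O–O cleavage), so one oxygen stays as the C3–C4 oxirane and the other leaves as the C8 alkoxide; the closest known reaction types are the intermolecular Weitz–Scheffer epoxidation of enones with a hydroperoxide and an amidine base and the intramolecular peroxy-Michael cyclisation of hydroperoxy enones. The C8–O–O chain is anchored through C7 on C6 and can reach C4 (1,3 to C6, side chain pseudo-axial) only across the face of the C6 substituent, so the oxygen arrives β at C4, opposite to the anti approach of an external peroxide. C3 is set in the same event because the oxirane must be cis-fused, so its C3–O bond forms on the β face and the methyl group ends α. In 5 the enolate carbon C3 lies outside the peroxide ring and can therefore reach the antiperiplanar alignment with the O–O bond that the closure needs. The step needs intramolecular delivery to beat bimolecular oxygen transfer (which would give the 3α,4α isomer); high dilution should secure this because only the tethered path is independent of concentration. It also needs addition to precede base-induced dehydration of the primary hydroperoxide; a non-nucleophilic amidine at low temperature without acylating agent favours addition. The isovalerate and the trans-diequatorial C1 centre should survive DBU, which is regenerated when the C8 alkoxide is protonated, so the step is a net isomerisation.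

Step 5
Reactants: 6 (1S,3S,4S,6S)-3,4-epoxy-6-(3-hydroxyprop-1-en-2-yl)-3-methyl-2-oxocyclohexyl 3-methylbutanoate
Product: 7 (1S,3S,4S,6R)-3,4-epoxy-6-[(2S)-2-(hydroxymethyl)oxiran-2-yl]-3-methyl-2-oxocyclohexyl 3-methylbutanoate
Conditions: Ti(OiPr)4 (10 mol %), L-(+)-diethyl tartrate (12 mol %), t-BuOOH, 4 Å molecular sieves, CH2Cl2, −20 °C
Reagents that add atoms: tert-butyl hydroperoxide, CC(C)(C)OO
Why: Sharpless asymmetric epoxidation of a 2-substituted allylic alcohol under reagent control; L-(+)-tartrate should deliver oxygen in the sense that turns methallyl alcohol into (S)-2-methylglycidol, giving the 7S epoxy alcohol, which corresponds to 7R once C8 is a carbonyl (priority change only). Catalytic titanium with sieves limits opening of the 2,2-disubstituted epoxy alcohol.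

Step 6
Reactants: 7 (1S,3S,4S,6R)-3,4-epoxy-6-[(2S)-2-(hydroxymethyl)oxiran-2-yl]-3-methyl-2-oxocyclohexyl 3-methylbutanoate
Product: 8 (1S,3S,4S,6R)-3,4-epoxy-6-[(2R)-2-formyloxiran-2-yl]-3-methyl-2-oxocyclohexyl 3-methylbutanoate
Conditions: Dess–Martin periodinane, NaHCO3, CH2Cl2, 0 °C to rt
Reagents that add atoms: none
Why: Dess–Martin oxidation of the primary alcohol under buffered conditions; C7 has no hydrogen, so the epoxy aldehyde cannot epimerise.

Step 7
Reactants: 8 (1S,3S,4S,6R)-3,4-epoxy-6-[(2R)-2-formyloxiran-2-yl]-3-methyl-2-oxocyclohexyl 3-methylbutanoate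
Product: 9 (1S,3S,4S,6R)-3,4-epoxy-6-[(2R)-2-(1-hydroxybut-3-en-1-yl)oxiran-2-yl]-3-methyl-2-oxocyclohexyl 3-methylbutanoate (C8 epimers)
Conditions: allylboronic acid pinacol ester, CH2Cl2, rt; aqueous work-up
Reagents that add atoms: 2-allyl-4,4,5,5-tetramethyl-1,3,2-dioxaborolane, C=CCB1OC(C)(C)C(C)(C)O1
Why: uncatalysed allylboration through a closed six-membered transition state; it is selective for the aldehyde over the hindered C2 ketone and the ester, and the new C8 carbinol centre is inconsequential because it is oxidised in step 9.

Step 8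
Reactants: 9 (1S,3S,4S,6R)-3,4-epoxy-6-[(2R)-2-(1-hydroxybut-3-en-1-yl)oxiran-2-yl]-3-methyl-2-oxocyclohexyl 3-methylbutanoate
Product: 10 (1S,3S,4S,6R)-3,4-epoxy-6-[(2R)-2-(1-hydroxy-4-methylpent-3-en-1-yl)oxiran-2-yl]-3-methyl-2-oxocyclohexyl 3-methylbutanoate (C8 epimers)
Conditions: 2-methylbut-2-ene (excess), second-generation Grubbs catalyst RuCl2(=CHPh)(H2IMes)(PCy3) (5 mol %), CH2Cl2, 40 °C
Reagents that add atoms: 2-methylbut-2-ene, CC=C(C)C
Why: olefin cross-metathesis that turns the terminal allyl group into a prenyl group with loss of propene; the substrate has no other alkene and the catalyst tolerates epoxide, ketone, ester and free alcohol.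

Step 9
Reactants: 10 (1S,3S,4S,6R)-3,4-epoxy-6-[(2R)-2-(1-hydroxy-4-methylpent-3-en-1-yl)oxiran-2-yl]-3-methyl-2-oxocyclohexyl 3-methylbutanoate
Product: 11 (1S,3S,4S,6R)-3,4-epoxy-3-methyl-6-[(2R)-2-(4-methylpent-3-enoyl)oxiran-2-yl]-2-oxocyclohexyl 3-methylbutanoate
Conditions: Dess–Martin periodinane, NaHCO3, CH2Cl2, 0 °C
Reagents that add atoms: none
Why: Dess–Martin oxidation converges both C8 epimers on one ketone; the bicarbonate buffer should keep the alkene in the β,γ-position.

Step 10
Reactants: 11 (1S,3S,4S,6R)-3,4-epoxy-3-methyl-6-[(2R)-2-(4-methylpent-3-enoyl)oxiran-2-yl]-2-oxocyclohexyl 3-methylbutanoate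
Product: 12 (1S,3S,4S,6R)-3,4-epoxy-6-{(2R)-2-[(E)-4-hydroperoxy-4-methylpent-2-enoyl]oxiran-2-yl}-3-methyl-2-oxocyclohexyl 3-methylbutanoate (CNP0131119.1)
Conditions: O2, tetraphenylporphyrin (cat.), hν (>495 nm), CDCl3, −10 °C
Reagents that add atoms: dioxygen, O=O
Why: Schenck ene reaction on the only alkene; oxygen adds to C11 with hydrogen abstraction from C9 (allylic and α to the ketone, on the more substituted side of the alkene), so the double bond moves into conjugation as the E isomer and the hydroperoxide appears only in the last step.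

## Compound list

1 | (R)-(−)-carvone | C1C(=O)C(C)=CC[C@H]1C(C)=C | starting material
2 | (5S,6S)-6-hydroxy-2-methyl-5-(prop-1-en-2-yl)cyclohex-2-en-1-one | O[C@@H]1C(=O)C(C)=CC[C@H]1C(C)=C | intermediate
3 | (1S,6S)-3-methyl-2-oxo-6-(prop-1-en-2-yl)cyclohex-3-en-1-yl 3-methylbutanoate | CC(C)CC(=O)O[C@@H]1C(=O)C(C)=CC[C@H]1C(C)=C | intermediate
4 | (1S,6S)-6-(3-hydroperoxyprop-1-en-2-yl)-3-methyl-2-oxocyclohex-3-en-1-yl 3-methylbutanoate | CC(C)CC(=O)O[C@@H]1C(=O)C(C)=CC[C@H]1C(=C)COO | intermediate
5 | bridged 1,2-dioxepane peroxy enolate (written as its neutral enol; O–O bridge from C8 to C4 on the β face) | CC(C)CC(=O)O[C@@H]1C(O)=C(C)[C@@H]2C[C@H]1C(=C)COO2 | intermediate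
6 | (1S,3S,4S,6S)-3,4-epoxy-6-(3-hydroxyprop-1-en-2-yl)-3-methyl-2-oxocyclohexyl 3-methylbutanoate | CC(C)CC(=O)O[C@@H]1C(=O)[C@@]2(C)O[C@H]2C[C@H]1C(=C)CO | intermediate
7 | (1S,3S,4S,6R)-3,4-epoxy-6-[(2S)-2-(hydroxymethyl)oxiran-2-yl]-3-methyl-2-oxocyclohexyl 3-methylbutanoate | CC(C)CC(=O)O[C@@H]1C(=O)[C@@]2(C)O[C@H]2C[C@H]1[C@]1(CO)CO1 | intermediate
8 | (1S,3S,4S,6R)-3,4-epoxy-6-[(2R)-2-formyloxiran-2-yl]-3-methyl-2-oxocyclohexyl 3-methylbutanoate | CC(C)CC(=O)O[C@@H]1C(=O)[C@@]2(C)O[C@H]2C[C@H]1[C@]1(C=O)CO1 | intermediate
9 | (1S,3S,4S,6R)-3,4-epoxy-6-[(2R)-2-(1-hydroxybut-3-en-1-yl)oxiran-2-yl]-3-methyl-2-oxocyclohexyl 3-methylbutanoate (C8 epimers) | CC(C)CC(=O)O[C@@H]1C(=O)[C@@]2(C)O[C@H]2C[C@H]1[C@]1(C(O)CC=C)CO1 | intermediate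
10 | (1S,3S,4S,6R)-3,4-epoxy-6-[(2R)-2-(1-hydroxy-4-methylpent-3-en-1-yl)oxiran-2-yl]-3-methyl-2-oxocyclohexyl 3-methylbutanoate (C8 epimers) | CC(C)CC(=O)O[C@@H]1C(=O)[C@@]2(C)O[C@H]2C[C@H]1[C@]1(C(O)CC=C(C)C)CO1 | intermediate
11 | (1S,3S,4S,6R)-3,4-epoxy-3-methyl-6-[(2R)-2-(4-methylpent-3-enoyl)oxiran-2-yl]-2-oxocyclohexyl 3-methylbutanoate | CC(C)CC(=O)O[C@@H]1C(=O)[C@@]2(C)O[C@H]2C[C@H]1[C@]1(C(=O)CC=C(C)C)CO1 | intermediate
12 | (1S,3S,4S,6R)-3,4-epoxy-6-{(2R)-2-[(E)-4-hydroperoxy-4-methylpent-2-enoyl]oxiran-2-yl}-3-methyl-2-oxocyclohexyl 3-methylbutanoate (CNP0131119.1) | CC(C)CC(=O)O[C@@H]1C(=O)[C@@]2(C)O[C@H]2C[C@H]1[C@]1(C(=O)/C=C/C(C)(C)OO)CO1 | target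

## Step count and risk

Total step count: 10. Longest linear sequence: 10 steps from 1.

Least certain steps:

Step 4 (key step). The most likely failure is bimolecular oxygen transfer competing with the tethered path, which would put the oxirane on the α face. The peroxy-Michael adduct could also stall as a cyclic peroxide, or the primary hydroperoxide could be dehydrated by base to the enal before it adds. The seven-membered delivery has no direct precedent, so its rate relative to these processes cannot be taken for granted. The fallback uses known chemistry, sets out from 3 and comes back at 6. Luche reduction (NaBH4, CeCl3·7H2O, MeOH, −78 °C; axial hydride, all-equatorial product) gives the allylic alcohol F1. Hydroxyl-directed epoxidation (VO(acac)2, t-BuOOH) gives the β-epoxy alcohol F2, and Dess–Martin oxidation gives the epoxy ketone F3. Allylic oxidation of the isopropenyl methyl group (SeO2 cat., t-BuOOH) then gives 6.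

Step 3. Singlet oxygen reacts slowly with a 1,1-disubstituted alkene, so physical quenching and slow photo-degradation of the α-acyloxy enone may win before conversion is complete. The fallback sets out from 3 and comes back at 4. Ene-type chlorination of the isopropenyl group (Ca(OCl)2, CO2, CH2Cl2–H2O) gives the allylic chloride F4, and silver-assisted perhydrolysis (AgOCOCF3, ethereal H2O2) replaces chloride by the hydroperoxide.

Step 5. Double diastereoselection with the C6 stereocentre may be mismatched and lower the facial selectivity, and titanium alkoxides may open the 2,2-disubstituted epoxy alcohol. The fallback sets out from 6 and comes back at 9, and relays the stereochemistry through C8 instead. MnO2 oxidation gives the enal F5. Brown allylboration with (−)-Ipc2B(allyl) (from (+)-α-pinene, Si-face selective, −78 °C) gives the (8S)-dienol F6. Hydroxyl-directed epoxidation (VO(acac)2, t-BuOOH), which is erythro-selective for 2-substituted allylic alcohols, should then place the oxirane on the required face of C7 and give 9 as its 8S epimer.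

Step 10. Hydrogen abstraction from the Z-methyl group instead of C9 would give the secondary hydroperoxide with an isopropenyl group, and the two modes are often close in rate for 2-methyl-2-alkenes. The fallback sets out from 8 and comes back at 12, and brings the hydroperoxide in as a protected building block. Vinylmagnesium bromide (CH2=CHMgBr, THF, −78 °C) gives the allylic alcohol F7, and Dess–Martin oxidation gives the vinyl ketone F8. Cross-metathesis with 2-methoxy-2-[(2-methylbut-3-en-2-yl)peroxy]propane (second-generation Hoveyda–Grubbs catalyst RuCl2(H2IMes)(=CH-C6H4-2-OiPr)) gives the E-configured peroxyketal F9. Mild acid (AcOH, THF, H2O) then releases 12.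

## Further compounds

F1 | step 4 | (1S,6S)-2β-hydroxy-3-methyl-6-(prop-1-en-2-yl)cyclohex-3-en-1-yl 3-methylbutanoate (C2–OH cis to the C6 substituent) | CC(C)CC(=O)O[C@@H]1[C@@H](O)C(C)=CC[C@H]1C(C)=C
F2 | step 4 | 3β,4β-epoxy-2β-hydroxy-3-methyl-6-(prop-1-en-2-yl)cyclohexyl 3-methylbutanoate | CC(C)CC(=O)O[C@@H]1[C@@H](O)[C@@]2(C)O[C@H]2C[C@H]1C(C)=C
F3 | step 4 | (1S,3S,4S,6S)-3,4-epoxy-3-methyl-2-oxo-6-(prop-1-en-2-yl)cyclohexyl 3-methylbutanoate | CC(C)CC(=O)O[C@@H]1C(=O)[C@@]2(C)O[C@H]2C[C@H]1C(C)=C
F4 | step 3 | (1S,6S)-6-(3-chloroprop-1-en-2-yl)-3-methyl-2-oxocyclohex-3-en-1-yl 3-methylbutanoate | CC(C)CC(=O)O[C@@H]1C(=O)C(C)=CC[C@H]1C(=C)CCl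
F5 | step 5 | (1S,3S,4S,6S)-3,4-epoxy-3-methyl-2-oxo-6-(3-oxoprop-1-en-2-yl)cyclohexyl 3-methylbutanoate | CC(C)CC(=O)O[C@@H]1C(=O)[C@@]2(C)O[C@H]2C[C@H]1C(=C)C=O
F6 | step 5 | (1S,3S,4S,6S)-3,4-epoxy-6-[(3S)-3-hydroxyhexa-1,5-dien-2-yl]-3-methyl-2-oxocyclohexyl 3-methylbutanoate | CC(C)CC(=O)O[C@@H]1C(=O)[C@@]2(C)O[C@H]2C[C@H]1C(=C)[C@@H](O)CC=C
F7 | step 10 | (1S,3S,4S,6R)-3,4-epoxy-6-[(2R)-2-(1-hydroxyprop-2-en-1-yl)oxiran-2-yl]-3-methyl-2-oxocyclohexyl 3-methylbutanoate (C8 epimers) | CC(C)CC(=O)O[C@@H]1C(=O)[C@@]2(C)O[C@H]2C[C@H]1[C@]1(C(O)C=C)CO1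
F8 | step 10 | (1S,3S,4S,6R)-6-[(2R)-2-acryloyloxiran-2-yl]-3,4-epoxy-3-methyl-2-oxocyclohexyl 3-methylbutanoate | CC(C)CC(=O)O[C@@H]1C(=O)[C@@]2(C)O[C@H]2C[C@H]1[C@]1(C(=O)C=C)CO1
F9 | step 10 | 2-methoxypropan-2-yl peroxyketal of 12 | CC(C)CC(=O)O[C@@H]1C(=O)[C@@]2(C)O[C@H]2C[C@H]1[C@]1(C(=O)/C=C/C(C)(C)OOC(C)(C)OC)CO1
A1 | alternative 1 | (1S,3R,4R,6S)-3,4-epoxy-3-methyl-2-oxo-6-(prop-1-en-2-yl)cyclohexyl 3-methylbutanoate (oxirane α, trans to the C6 substituent) | CC(C)CC(=O)O[C@@H]1C(=O)[C@]2(C)O[C@@H]2C[C@H]1C(C)=C
A2 | alternative 2 | (S)-cyclohex-2-en-1-yl 2,2-dimethyl-1,3-dioxolane-4-carboxylate | CC1(C)OCC(O1)C(=O)O[C@@H]1C=CCCC1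
A3 | alternative 2 | 4-(cyclohex-2-en-1-yl)-2,2-dimethyl-1,3-dioxolane-4-carboxylic acid with C6 and C7 configured as in 12 | C1=CCCC[C@H]1[C@]2(C(=O)O)COC(C)(C)O2
A4 | alternative 3 | (1S,6R)-6-(2-chloroacetyl)-3-methyl-2-oxocyclohex-3-en-1-yl 3-methylbutanoate | CC(C)CC(=O)O[C@@H]1C(=O)C(C)=CC[C@H]1C(=O)CCl
A5 | alternative 3 | spiro-oxirane bearing the 2-(3-methylbut-2-enyl)-1,3-dithian-2-yl group at C7, C6 and C7 configured as in 12 | CC(C)CC(=O)O[C@@H]1C(=O)C(C)=CC[C@H]1[C@]1(C2(CC=C(C)C)SCCCS2)CO1
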